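**Plan** (locants: flavanone unprimed, its 2-aryl ring primed, flavone double-primed)

1. Retrosynthesis: remove the three O-benzyl groups and the C4 N-sulfinyl imine helper; then cut C2–C3 and O1–C8a of the flavanone pyranone ring (ring C) in one operation, giving ring A fluoro-ketimine 13 and biaryl aldehyde 8; last cut the C3'–C8'' biaryl bond of 8 to iodoflavone 4 and boronate 7.
2. Forward: acacetin is 7''-O-methylated, 5''-O-benzylated and iodinated at C8''; Suzuki–Miyaura coupling with the formylphenyl boronate gives 8, with the flavone and the future ring B complete. Ring A comes from 3,5-difluoroanisole as ketimine 13; the annulation of 13 onto the CHO of 8 builds ring C last; imine hydrolysis and hydrogenolysis finish.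
3. Enabling feature: flavanone C4 is α to C3 and sits on C4a, ortho to C8a of ring A. Carried as C=N–S(O)tBu it makes C3 a carbon nucleophile for the aldehyde carbon (C2) and C8a–F an SNAr acceptor for the aldehyde oxygen (O1). The ring A oxygens at C5 and C7 are meta to C8a and do not retard the substitution.
4. Stereochemistry: C2 (S), the only stereocentre, is set in the C2–C3 bond formation by the (R)-tert-butanesulfinyl auxiliary; the C2–O1 bond is never broken afterwards and all later steps are acidic or neutral.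

Key step: step 10

Remark: the sense of induction of the sulfinyl aza-enolate addition is taken as (R) at sulfur giving (S) at the new carbinol carbon; if the adduct proves to be the C2 epimer, (S)-2-methylpropane-2-sulfinamide is used in step 9 and nothing else changes.
Remark: the C3'–C8'' biaryl axis (three small ortho substituents) is treated as freely rotating, so no axial configuration has to be set.

**Route**

Step 1
Reactants: 1 acacetin (5,7-dihydroxy-2-(4-methoxyphenyl)-4H-chromen-4-one)
Product: 2 5-hydroxy-7-methoxy-2-(4-methoxyphenyl)-4H-chromen-4-one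
Conditions: MeI (1.1 equiv), K2CO3, acetone, reflux
Reagents that add atoms: iodomethane, CI
Why: Williamson O-methylation should be selective for the acidic, unchelated 7-OH because the 5-OH is held in a hydrogen bond to the C4 carbonyl.

Step 2
Reactants: 2 5-hydroxy-7-methoxy-2-(4-methoxyphenyl)-4H-chromen-4-one
Product: 3 5-(benzyloxy)-7-methoxy-2-(4-methoxyphenyl)-4H-chromen-4-one
Conditions: BnBr, K2CO3, DMF, 80 °C
Reagents that add atoms: benzyl bromide, BrCc1ccccc1
Why: Williamson benzylation of the chelated 5-OH under forcing conditions masks the last phenol, so that iodination goes to C8 and the later aza-enolate is not quenched.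

Step 3
Reactants: 3 5-(benzyloxy)-7-methoxy-2-(4-methoxyphenyl)-4H-chromen-4-one
Product: 4 5-(benzyloxy)-8-iodo-7-methoxy-2-(4-methoxyphenyl)-4H-chromen-4-one
Conditions: NIS, CF3CO2H (cat.), MeCN, rt
Reagents that add atoms: N-iodosuccinimide, O=C1CCC(=O)N1I
Why: Electrophilic aromatic iodination of the fully O-alkylated ring is expected at C8 (para to the 5-benzyloxy group, ortho to 7-OMe, less hindered than C6 between two alkoxy groups), the usual outcome for 5,7-dialkoxyflavones.

Step 4
Reactants: 5 3-bromo-4-hydroxybenzaldehyde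
Product: 6 4-(benzyloxy)-3-bromobenzaldehyde
Conditions: BnBr, K2CO3, DMF, rt
Reagents that add atoms: benzyl bromide, BrCc1ccccc1
Why: Williamson benzylation protects the phenol that must pass through the organometallic steps and is removed at the end with the other benzyl groups.

Step 5
Reactants: 6 4-(benzyloxy)-3-bromobenzaldehyde
Product: 7 4-(benzyloxy)-3-(4,4,5,5-tetramethyl-1,3,2-dioxaborolan-2-yl)benzaldehyde
Conditions: B2pin2, PdCl2(dppf) (dppf = 1,1'-bis(diphenylphosphino)ferrocene), KOAc, 1,4-dioxane, 90 °C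
Reagents that add atoms: bis(pinacolato)diboron, CC1(C)OB(OC1(C)C)B1OC(C)(C)C(C)(C)O1
Why: Miyaura borylation of the aryl bromide tolerates the aldehyde under the weak acetate base.

Step 6
Reactants: 4 5-(benzyloxy)-8-iodo-7-methoxy-2-(4-methoxyphenyl)-4H-chromen-4-one; 7 4-(benzyloxy)-3-(4,4,5,5-tetramethyl-1,3,2-dioxaborolan-2-yl)benzaldehyde
Product: 8 4-(benzyloxy)-3-[5-(benzyloxy)-7-methoxy-2-(4-methoxyphenyl)-4-oxo-4H-chromen-8-yl]benzaldehyde
Conditions: Pd(OAc)2, SPhos (2-dicyclohexylphosphino-2',6'-dimethoxybiphenyl), K3PO4, toluene/H2O, 90 °C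
Reagents that add atoms: none
Why: Suzuki–Miyaura coupling with an electron-rich bulky biarylphosphine should join the two arenes across the tri-ortho-substituted C3'–C8'' bond and leave aldehyde, flavone and benzyl ethers untouched.

Step 7
Reactants: 9 3,5-difluoroanisole
Product: 11 1-(2,6-difluoro-4-methoxyphenyl)ethanone, via 2,6-difluoro-4-methoxyphenyllithium 10 (not isolated)
Conditions: n-BuLi, THF, −78 °C; MeC(O)N(OMe)Me, −78 → 0 °C; 1 M HCl work-up
Reagents that add atoms: N-methoxy-N-methylacetamide, CON(C)C(C)=O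
Why: Directed ortho-lithiation should occur at the most acidic C–H between the two fluorines, and the aryllithium is acylated once through the stable chelated tetrahedral adduct of the N-methoxy-N-methylamide (Weinreb ketone synthesis).

Step 8
Reactants: 11 1-(2,6-difluoro-4-methoxyphenyl)ethanone
Product: 12 1-[2-(benzyloxy)-6-fluoro-4-methoxyphenyl]ethanone
Conditions: BnONa (1.0 equiv, 1 M in BnOH), THF, 0 °C → rt
Reagents that add atoms: sodium benzyloxide, [Na+].[O-]Cc1ccccc1
Why: SNAr at a fluorine ortho to the acetyl group replaces one of two equivalent fluorides by benzyl oxide, and the new donor should slow a second substitution.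

Step 9
Reactants: 12 1-[2-(benzyloxy)-6-fluoro-4-methoxyphenyl]ethanone
Product: 13 (R,E)-N-{1-[2-(benzyloxy)-6-fluoro-4-methoxyphenyl]ethylidene}-2-methylpropane-2-sulfinamide
Conditions: (R)-t-BuS(O)NH2, Ti(OEt)4, THF, 70 °C
Reagents that add atoms: (R)-2-methylpropane-2-sulfinamide, CC(C)(C)[S@@](=O)N
Why: Ti(OEt)4-mediated condensation (water taken up by the titanium alkoxide) gives the N-sulfinyl ketimine that serves as chiral auxiliary, SNAr activator and ketone surrogate.

Step 10
Reactants: 13 (R,E)-N-{1-[2-(benzyloxy)-6-fluoro-4-methoxyphenyl]ethylidene}-2-methylpropane-2-sulfinamide; 8 4-(benzyloxy)-3-[5-(benzyloxy)-7-methoxy-2-(4-methoxyphenyl)-4-oxo-4H-chromen-8-yl]benzaldehyde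
Product: 16 (R)-N-[(2S,4E)-5-(benzyloxy)-2-{4-(benzyloxy)-3-[5-(benzyloxy)-7-methoxy-2-(4-methoxyphenyl)-4-oxo-4H-chromen-8-yl]phenyl}-7-methoxy-2,3-dihydro-4H-chromen-4-ylidene]-2-methylpropane-2-sulfinamide, via magnesium aza-enolate 14 (not isolated), via magnesium aldolate 15 (not isolated)
Conditions: 13 (1.3 equiv), LDA (1.25 equiv), THF, −78 °C; MgBr2·OEt2 (2 equiv), −78 °C; 8, −78 °C; then DMPU, −78 → 40 °C
Reagents that add atoms: none
Why: Proposed new method: the magnesium aza-enolate 14 adds through its CH2 carbon to the aldehyde of 8 in a closed, magnesium-bridged transition state (C2–C3 bond), and on warming the bromomagnesium alkoxide 15 attacks the fluorine-bearing C8a of ring A, ortho to the C=N group, to give a Meisenheimer anion delocalised into the sulfinylimine that expels fluoride (O1–C8a bond), a formal oxa-[4+2] annulation of C=O with the C3–C4–C4a–C8a unit. The closest known reaction types are the diastereoselective addition of N-tert-butanesulfinyl metalloenamines to aldehydes and the intramolecular SNAr of alkoxides on ortho-fluoroaryl ketones and imines, whose union in one flask has not been shown. The pyranone ring closes by a 6-exo-trig addition–elimination at the arene carbon after the intermolecular C–C bond formation. The C2 stereocentre is set in the addition by the sulfur stereocentre ((R) at sulfur is expected to give (2S)) and is untouched by the closure, which makes the aryl–O bond with retention at C2; because the auxiliary stays on the molecule, any retro-addition is followed by re-addition under the same control, and the minor diastereomer can be removed from 16 by chromatography or crystallisation. The step needs attack at the aldehyde and not at the flavone carbonyl (the aldehyde is far more electrophilic at −78 °C), closure at C–F and not at C–OBn (fluoride is much the better SNAr leaving group, and the C5 and C7 oxygens are meta to C8a), and ring closure ahead of loss of water to the azachalcone (the oxygen stays a chelated magnesium alkoxide, a poor leaving group that should become a competent nucleophile once DMPU is added).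

Step 11
Reactants: 16 (R)-N-[(2S,4E)-5-(benzyloxy)-2-{4-(benzyloxy)-3-[5-(benzyloxy)-7-methoxy-2-(4-methoxyphenyl)-4-oxo-4H-chromen-8-yl]phenyl}-7-methoxy-2,3-dihydro-4H-chromen-4-ylidene]-2-methylpropane-2-sulfinamide
Product: 17 (2S)-5-(benzyloxy)-2-{4-(benzyloxy)-3-[5-(benzyloxy)-7-methoxy-2-(4-methoxyphenyl)-4-oxo-4H-chromen-8-yl]phenyl}-7-methoxy-2,3-dihydro-4H-chromen-4-one
Conditions: 1 M HCl (aq), THF, 0 °C → rt
Reagents that add atoms: water, O
Why: Mild aqueous-acid hydrolysis of the N-sulfinyl ketimine returns the C4 ketone and releases the auxiliary without base, so C2 cannot epimerise by ring opening to the chalcone.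

Step 12
Reactants: 17 (2S)-5-(benzyloxy)-2-{4-(benzyloxy)-3-[5-(benzyloxy)-7-methoxy-2-(4-methoxyphenyl)-4-oxo-4H-chromen-8-yl]phenyl}-7-methoxy-2,3-dihydro-4H-chromen-4-one
Product: 18 (2S)-5-hydroxy-2-{4-hydroxy-3-[5-hydroxy-7-methoxy-2-(4-methoxyphenyl)-4-oxo-4H-chromen-8-yl]phenyl}-7-methoxy-2,3-dihydro-4H-chromen-4-one
Conditions: H2 (1 atm), 10% Pd on carbon, EtOAc/THF, rt
Reagents that add atoms: none
Why: Catalytic hydrogenolysis of the three aryl benzyl ethers under neutral conditions should free both 5-hydroxy groups and the 4'-hydroxy group without touching the base-sensitive C2 centre or the methyl ethers, provided it is stopped after uptake for three benzyl groups.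

**Compound list**

1 | acacetin, 5,7-dihydroxy-2-(4-methoxyphenyl)-4H-chromen-4-one | COc1ccc(cc1)-c1cc(=O)c2c(O)cc(O)cc2o1 | starting material
2 | 5-hydroxy-7-methoxy-2-(4-methoxyphenyl)-4H-chromen-4-one | COc1ccc(cc1)-c1cc(=O)c2c(O)cc(OC)cc2o1 | intermediate
3 | 5-(benzyloxy)-7-methoxy-2-(4-methoxyphenyl)-4H-chromen-4-one | COc1ccc(cc1)-c1cc(=O)c2c(OCc3ccccc3)cc(OC)cc2o1 | intermediate
4 | 5-(benzyloxy)-8-iodo-7-methoxy-2-(4-methoxyphenyl)-4H-chromen-4-one | COc1ccc(cc1)-c1cc(=O)c2c(OCc3ccccc3)cc(OC)c(I)c2o1 | intermediate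
5 | 3-bromo-4-hydroxybenzaldehyde | O=Cc1ccc(O)c(Br)c1 | starting material
6 | 4-(benzyloxy)-3-bromobenzaldehyde | O=Cc1ccc(OCc2ccccc2)c(Br)c1 | intermediate
7 | 4-(benzyloxy)-3-(4,4,5,5-tetramethyl-1,3,2-dioxaborolan-2-yl)benzaldehyde | O=Cc1ccc(OCc2ccccc2)c(c1)B1OC(C)(C)C(C)(C)O1 | intermediate
8 | 4-(benzyloxy)-3-[5-(benzyloxy)-7-methoxy-2-(4-methoxyphenyl)-4-oxo-4H-chromen-8-yl]benzaldehyde | O=Cc1ccc(OCc2ccccc2)c(c1)-c1c(OC)cc(OCc2ccccc2)c2c(=O)cc(-c3ccc(OC)cc3)oc12 | intermediate
9 | 3,5-difluoroanisole | COc1cc(F)cc(F)c1 | starting material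
10 | 2,6-difluoro-4-methoxyphenyllithium | COc1cc(F)c([Li])c(F)c1 | intermediate (not isolated)
11 | 1-(2,6-difluoro-4-methoxyphenyl)ethanone | CC(=O)c1c(F)cc(OC)cc1F | intermediate
12 | 1-[2-(benzyloxy)-6-fluoro-4-methoxyphenyl]ethanone | CC(=O)c1c(F)cc(OC)cc1OCc1ccccc1 | intermediate
13 | (R,E)-N-{1-[2-(benzyloxy)-6-fluoro-4-methoxyphenyl]ethylidene}-2-methylpropane-2-sulfinamide | CC(C)(C)[S@@](=O)/N=C(\C)c1c(F)cc(OC)cc1OCc1ccccc1 | intermediate
14 | bromomagnesium aza-enolate of 13, (R)-N-(bromomagnesio)-N-{1-[2-(benzyloxy)-6-fluoro-4-methoxyphenyl]ethenyl}-2-methylpropane-2-sulfinamide | CC(C)(C)[S@@](=O)N([Mg]Br)C(=C)c1c(F)cc(OC)cc1OCc1ccccc1 | intermediate (not isolated)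
15 | bromomagnesium alkoxide of the (R)-sulfinyl, (3S)-3-hydroxy ketimine (open-chain aldol adduct of 13 and 8) | CC(C)(C)[S@@](=O)/N=C(\C[C@H](O[Mg]Br)c1ccc(OCc2ccccc2)c(c1)-c1c(OC)cc(OCc2ccccc2)c2c(=O)cc(-c3ccc(OC)cc3)oc12)c1c(F)cc(OC)cc1OCc1ccccc1 | intermediate (not isolated)
16 | (R)-N-[(2S,4E)-5-(benzyloxy)-2-{4-(benzyloxy)-3-[5-(benzyloxy)-7-methoxy-2-(4-methoxyphenyl)-4-oxo-4H-chromen-8-yl]phenyl}-7-methoxy-2,3-dihydro-4H-chromen-4-ylidene]-2-methylpropane-2-sulfinamide | CC(C)(C)[S@@](=O)/N=C1/c2c(OCc3ccccc3)cc(OC)cc2O[C@@H](C1)c1ccc(OCc2ccccc2)c(c1)-c1c(OC)cc(OCc2ccccc2)c2c(=O)cc(-c3ccc(OC)cc3)oc12 | intermediate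
17 | (2S)-5-(benzyloxy)-2-{4-(benzyloxy)-3-[5-(benzyloxy)-7-methoxy-2-(4-methoxyphenyl)-4-oxo-4H-chromen-8-yl]phenyl}-7-methoxy-2,3-dihydro-4H-chromen-4-one | O=C1C[C@@H](c2ccc(OCc3ccccc3)c(c2)-c2c(OC)cc(OCc3ccccc3)c3c(=O)cc(-c4ccc(OC)cc4)oc23)Oc2cc(OC)cc(OCc3ccccc3)c12 | intermediate
18 | (2S)-5-hydroxy-2-{4-hydroxy-3-[5-hydroxy-7-methoxy-2-(4-methoxyphenyl)-4-oxo-4H-chromen-8-yl]phenyl}-7-methoxy-2,3-dihydro-4H-chromen-4-one | COc1ccc(-c2cc(=O)c3c(O)cc(OC)c(-c4cc([C@@H]5CC(=O)c6c(O)cc(OC)cc6O5)ccc4O)c3o2)cc1 | target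

**Step count and risks**

Total steps: 12. Longest linear sequence: 7 steps (1, 2, 3, 6, 10, 11, 12).

Steps most likely to fail:

1. Step 10 (the proposed new method). The ring closure of the magnesium alkoxide may be too slow, so that retro-addition, loss of water to the azachalcone or sulfinyl transfer from nitrogen to oxygen take over; facial control in the addition may also be poor. Fallback, by known chemistry that closes O1–C2 instead, setting out from aldehyde 8: commercial 1-(2,6-dihydroxy-4-methoxyphenyl)ethanone is mono-benzylated (BnBr, K2CO3, acetone, reflux) to 1-[2-(benzyloxy)-6-hydroxy-4-methoxyphenyl]ethanone F1. Claisen–Schmidt condensation of F1 with 8 (KOH, EtOH/THF, rt) should give (E)-1-[2-(benzyloxy)-6-hydroxy-4-methoxyphenyl]-3-{4-(benzyloxy)-3-[5-(benzyloxy)-7-methoxy-2-(4-methoxyphenyl)-4-oxo-4H-chromen-8-yl]phenyl}prop-2-en-1-one F2. NaOAc in refluxing EtOH closes it by oxa-Michael addition to the racemic flavanone, rac-5-(benzyloxy)-2-{4-(benzyloxy)-3-[5-(benzyloxy)-7-methoxy-2-(4-methoxyphenyl)-4-oxo-4H-chromen-8-yl]phenyl}-7-methoxy-2,3-dihydro-4H-chromen-4-one F3. Preparative HPLC on a cellulose tris(3,5-dimethylphenylcarbamate) phase separates the enantiomers; the (2S) enantiomer is compound 17, where the route resumes at step 12.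

2. Step 6. Transmetalation and reductive elimination at the congested palladium centre may be slow, so that protodeboronation of the electron-rich ortho-alkoxy boronate and dehalogenation of the iodide take over. Fallback with the roles of the partners exchanged, setting out from iodide 4: Miyaura borylation (B2pin2, PdCl2(dppf), KOAc, 1,4-dioxane, 90 °C) gives 5-(benzyloxy)-7-methoxy-2-(4-methoxyphenyl)-8-(4,4,5,5-tetramethyl-1,3,2-dioxaborolan-2-yl)-4H-chromen-4-one F4, which is coupled with the small, unhindered bromide 6 (Pd(OAc)2, SPhos, K3PO4, toluene/H2O) to come back to 8.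

3. Step 12. Over-reduction may occur before the third benzyl group is lost: saturation of the flavone C2''=C3'' bond or hydrogenolytic opening of the benzylic C2–O1 bond of the flavanone. Fallback without hydrogen, setting out from 17: Lewis-acid debenzylation with BCl3 and pentamethylbenzene as benzyl-cation scavenger (CH2Cl2, −78 °C, aqueous work-up) should cleave the three aryl benzyl ethers, leave the methyl ethers, and give 18 directly; no new compound arises (F0).

Further compounds
F1 | step 10 | 1-[2-(benzyloxy)-6-hydroxy-4-methoxyphenyl]ethanone | CC(=O)c1c(O)cc(OC)cc1OCc1ccccc1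
F2 | step 10 | (E)-1-[2-(benzyloxy)-6-hydroxy-4-methoxyphenyl]-3-{4-(benzyloxy)-3-[5-(benzyloxy)-7-methoxy-2-(4-methoxyphenyl)-4-oxo-4H-chromen-8-yl]phenyl}prop-2-en-1-one | O=C(/C=C/c1ccc(OCc2ccccc2)c(c1)-c1c(OC)cc(OCc2ccccc2)c2c(=O)cc(-c3ccc(OC)cc3)oc12)c1c(O)cc(OC)cc1OCc1ccccc1
F3 | step 10 | rac-5-(benzyloxy)-2-{4-(benzyloxy)-3-[5-(benzyloxy)-7-methoxy-2-(4-methoxyphenyl)-4-oxo-4H-chromen-8-yl]phenyl}-7-methoxy-2,3-dihydro-4H-chromen-4-one | O=C1CC(c2ccc(OCc3ccccc3)c(c2)-c2c(OC)cc(OCc3ccccc3)c3c(=O)cc(-c4ccc(OC)cc4)oc23)Oc2cc(OC)cc(OCc3ccccc3)c12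
F4 | step 6 | 5-(benzyloxy)-7-methoxy-2-(4-methoxyphenyl)-8-(4,4,5,5-tetramethyl-1,3,2-dioxaborolan-2-yl)-4H-chromen-4-one | COc1ccc(cc1)-c1cc(=O)c2c(OCc3ccccc3)cc(OC)c(B3OC(C)(C)C(C)(C)O3)c2o1
F0 | step 12 | none | none
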